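The constants stand for no real mixture; the result is computed.

Time is the scale to set first, for the same charges handled in different vessels.

common to all: precatalyst 4.0 µM
- south-east: substrate 2.0 mM; partner 2.10 mM; a single well-mixed tank run continuously and read at steady state, 5.0 min in it on average
- west: substrate 2.0 mM; partner 2.10 mM (fed, over 5.00 min); all but partner at the start; partner goes in evenly over 5.00 min, the run ends at 5.0 min; time 5.0 min
- east: substrate 2.0 mM; partner 2.10 mM; everything together in a closed stirred flask, run for 5.0 min; time 5.0 min
- north-west: substrate 2.0 mM (fed, over 5.00 min); partner 2.10 mM; all but substrate at the start; substrate goes in evenly over 5.00 min, the run ends at 5.0 min; time 5.0 min

    substrate + catalyst → catalyst + intermediate (k1 = 7870 /M/s)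
    partner + catalyst + intermediate → catalyst + target (k2 = 5.69 × 10⁵ /M²/s)
    2 substrate → self-condensation product (k3 = 3.04 /M/s)
    2 substrate → homo dimer (k4 = 0.0272 /M/s)
    partner + precatalyst → catalyst + spent reagent (k5 = 3.55 /M/s)

- percent here means substrate units held: one self-condensation product or homo dimer counts as two
- where a step has two of a species, its rate is k times that concentration squared, and two are used at each turn
- the stated concentrations are those of everything mixed, before any reaction; amounts are the same in each set-up
- the feed brings no volume worth counting
- run time (west): 5.0 min

1. the set-up with the highest amount of target at the outlet or at the end, in percent of the substrate put in ("none" if the first two lie within 2 percentage points) (south-east / west / east / north-west / none)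
2. amount of target at the outlet or at the end, in percent of the substrate put in, south-east
3. amount of target at the outlet or at the end, in percent of the substrate put in, west
4. amount of target at the outlet or at the end, in percent of the substrate put in, east
5. amount of target at the outlet or at the end, in percent of the substrate put in, north-west

My reckoning reads two clocks from the charges. With partner at the whole of its charge, precatalyst becomes catalyst with a time constant of 2.24 min. Intermediate is pseudo-first-order in its step to target, and its turnover time, the time in which it falls by a factor e with the whole partner and the whole catalyst at work, is 3.49 min. Exposure is the run counted in turnover times, each moment weighted by the fractions of partner and catalyst then present. With partner counted as unconsumed, intermediate standing from the start keeps at least the share exp(-exposure), and intermediate formed later meets less exposure, so one minus that share is a ceiling on target's share of target plus intermediate.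

Turn the question round: a run leaving 10.0% of that intermediate unconverted needs an exposure of 2.3. East, with partner counted at its charge and catalyst growing, is reckoned at 0.861, a ceiling of 57.7%. West, with partner counted as rising evenly, is reckoned at 0.285, a ceiling of 24.8%. Both stand below the requirement, east by a factor 2.67 and west by 8.07. This reckoning puts the ceiling of east above that of west, gives shares rather than yields, and stops short of placing the tank or north-west.

The forecast names south-east, with 30.2% for south-east, 6.5% for west, 27.5% for east and 23.5% for north-west, holding that “withholding partner starves activation and west collapses”.

The simulation also gives south-east: 30.5% in south-east, 6.76% in west, 26.1% in east and 24.7% in north-west. West ends with 6.76% target beside 28.1% intermediate, a share of 19.4%, below its ceiling. The neighbour of west charged with 8.4 mM of partner has a turnover time of 0.872 min and an activation time of 0.559 min, so its exposure is 2.23 and its ceiling 89.2%. That neighbour ends with 39.7% target and 7.78% intermediate, a share of 83.6%.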